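Slowness comes early in these runs: the substrate stops falling short of zero, and of oak and cedar, which have the same equivalents of partner, it stops lower in cedar, the stronger solution.

| flask | substrate | partner | remark | time |
|---|---|---|---|---|
| oak | 0.050 M | 1 equiv (in portions, 4) | run made earlier; portions every 25 min |  |
| cedar | 0.20 M | 1 equiv (in portions, 4) | run made earlier; portions every 25 min |  |
| elm | 0.10 M | 0.50 equiv (in portions, 4) | run made earlier; portions every 25 min |  |
| flask | 0.10 M | 1.00 equiv (in portions, 4) | the portions of partner follow each other after 25 min, the first at the start | 2.0 d |

| run | time / h | substrate / % | target / % |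
|---|---|---|---|
| oak | 6.00 | 10 | 22 |
| oak | 12.0 | 9 | 23 |
| oak | 15.0 | 10 | 24 |
| oak | 25.0 | 11 | 24 |
| oak | 30.0 | 6 | 26 |
| cedar | 2.50 | 7 | 18 |
| cedar | 8.00 | 2 | 26 |
| cedar | 12.0 | 5 | 26 |
| cedar | 20.0 | 3 | 27 |
| cedar | 30.0 | 2 | 27 |
| elm | 6.00 | 50 | 14 |
| elm | 12.0 | 54 | 9 |
| elm | 15.0 | 53 | 12 |
| elm | 25.0 | 52 | 13 |
| elm | 30.0 | 50 | 15 |

(readings scatter by 2 percentage points)

- the reaction counts as stopped when no species that holds the substrate changes by six tenths of a point or more over the second half of the time

* which holds at 2.0 d: what has brought the reaction to rest, or that it has not come to rest (forward and back rates have come level / it is still moving / the partner has run out first / all of the substrate has reacted)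
* conversion of substrate at 2.0 d
* amount of target at 2.0 d, in percent of the substrate charged
* amount of isomer of the product at 2.0 d, in percent of the substrate charged

This is our own reckoning. We suppose that partner reacts with substrate and also decays slowly by itself. Let x be the fraction of substrate left.

1. The rule. The reaction slows as x falls, so partner lost per partner used grows as w/x. Summed from the start, the loss is w·ln(1/x). With equal charges, the run stops when that loss equals x.

2. The runs. Oak rests near 9.20% and cedar, from 8.00 h on, near 3.00%. These are readings, with a scatter of 2 percentage points. The rule gives w = 3.86% for oak and 0.856% for cedar. We take w to vary inversely with strength, so at 0.10 M the two average to 1.82%. This w is the break-even fraction, the x at which partner is lost as fast as it reacts.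

3. First instants. In the flask x is near one, so the loss is about 1.82% of the partner used.

4. Middle. At x = 0.5 the loss per partner used is 3.64%, and the summed loss is 1.26% of the charge.

5. End. Oak and cedar each lie a factor 2.00 from the flask, so we start from their geometric middle, 5.25%. Two rounds of the rule give x = 5.32%. Partner is then the limiting reagent, and we expect it to run out. Conversion is 94.7%. Target has held about 26.8% of what reacted, which gives 25.4% target. Counting the rest as isomer gives 69.3%.

The forecast gives forward and back rates have come level, conversion 94%, target 25.3% and isomer 68.7%, and says “has reached equilibrium well before 2 d”.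

The flask gives the partner has run out first, with conversion 95.2%, target 25.1% and isomer 70.2%.

    substrate + partner → intermediate (k = 38.0 M⁻¹ h⁻¹)
    intermediate → target (k = 0.610 h⁻¹)
    partner → decomposed reagent (k = 0.0600 h⁻¹)
    target ⇌ isomer of the product (K = 2.80, k = 5.00 h⁻¹)

The flask is at rest: at 2.00 d partner stands at 0% and substrate at 4.8%. With that x, w gives a loss of 5.53%, and the decomposed reagent, 0.00480 M, is 4.80% of the charge. The neighbour flask with 0.250 equiv of partner keeps 75.4% substrate; there w gives 0.514%, and its decomposed reagent is 0.445%. Ten times the time leaves conversion at 95.2%, target at 25.1% and isomer at 70.2%. The substrate half-life at 2.00 d is 9600 d, longer than the asked time. With 38 M⁻¹ h⁻¹, that half-life means a trace of partner, and this trace lets the added 18.0 d take at most 7.9 × 10⁻⁵ points from the substrate.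

The earlier runs and the new flask were computed with constants of no real substance.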